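**Retrosynthetic overview**

- Numbering: C7/C7' are the benzylic CH2 groups, C8 the CH, C8' the tertiary carbinol carbon, C9/C9' the CH2OH carbons. The feature used: C8 and C8' each carry one CH2OH arm and one CH2–(4-hydroxy-3-methoxyphenyl) arm, and the two aryl rings are identical. Joining C7 to C9 and C7' to C9' through oxygen therefore folds all six core carbons into an achiral 3,3'-bioxetane (ring A at C8', ring B at C8).
- Last disconnection: the three O-benzyl groups (two phenols and the C8' hydroxyl), removed together by hydrogenolysis.
- Key disconnection: aryl–C7 and aryl–C7' in one operation, back to 3-(benzyloxy)-3,3'-bioxetane and two molecules of O-benzyl-4-bromoguaiacol. In the forward sense a twofold reductive arylative oxetane opening sets C8 and C8'.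
- Bis-oxetane: the C8–C8' bond comes from a samarium Barbier addition of 3-iodooxetane to oxetan-3-one, followed by O-benzylation.
- Ring order: no ring is formed in the route. Both oxetanes and both arenes are bought in, and rings A and B are opened in the key step.

Key step: step 4

Remark: which hand of the titanocene gives the (8R,8'R) series cannot be predicted and is assumed to be settled in a pilot run; both hands are accessible from (−)- or (+)-menthol, and the route is written for the hand that gives 8R,8'R.

**Route**

Step 1
Reactants: 1 oxetan-3-one; 2 3-iodooxetane
Product: 3 3-(oxetan-3-yl)oxetan-3-ol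
Conditions: SmI2 (2.5 equiv), HMPA, THF, 0 °C, 1 and 2 added together as one solution; aq. NH4Cl
Reagents that add atoms: none
Why: Samarium Barbier reaction: divalent samarium reduces the C–I bond of 2 to the oxetan-3-yl radical and then the organosamarium, which should be trapped at once by the strained, strongly electrophilic ketone 1 present in the same flask before ring-opening β-alkoxide elimination can compete, while the in-plane C–O bonds of 1 lie orthogonal to the ketyl π system and so should resist reductive α-C–O cleavage.

Step 2
Reactants: 3 3-(oxetan-3-yl)oxetan-3-ol
Product: 4 3-(benzyloxy)-3-(oxetan-3-yl)oxetane (3-(benzyloxy)-3,3'-bioxetane; ring A is the oxetane bearing the benzyloxy group and holds C8', ring B is the oxetan-3-yl ring and holds C8)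
Conditions: NaH, BnBr, n-Bu4NI (cat.), DMF, 0 °C → rt
Reagents that add atoms: benzyl bromide, BrCc1ccccc1
Why: Williamson etherification of a tertiary alkoxide that is unusually accessible because the oxetane ties back two of its three carbon substituents, with both oxetane rings inert to hydride base and bromide at room temperature.

Step 3
Reactants: 5 4-bromo-2-methoxyphenol
Product: 6 1-(benzyloxy)-4-bromo-2-methoxybenzene
Conditions: BnBr, K2CO3, acetone, reflux
Reagents that add atoms: benzyl bromide, BrCc1ccccc1
Why: Williamson etherification of the phenoxide with benzyl bromide, under which the aryl bromide is untouched.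

Step 4
Reactants: 4 3-(benzyloxy)-3-(oxetan-3-yl)oxetane; 6 1-(benzyloxy)-4-bromo-2-methoxybenzene (two molecules incorporated, used in excess)
Product: 9 (2R,3R)-2-(benzyloxy)-2,3-bis{[4-(benzyloxy)-3-methoxyphenyl]methyl}butane-1,4-diol, via ring-B-opened monoaryl alcohol 7 (not isolated), via ring-A-opened monoaryl alcohol 8 (not isolated)
Conditions: NiCl2(dme) (10 mol%), 2,2'-bipyridine (10 mol%), (neomenthyl-C5H4)2TiCl2 (20 mol%), Mn (4 equiv), Et3N·HCl (3 equiv), DMPU, 25–40 °C, 6 (3 equiv) added in portions
Reagents that add atoms: none
Why: Proposed new method: trivalent titanium, formed from (neomenthyl-C5H4)2TiCl2 and Mn, should bind an oxetane oxygen of 4 and homolyse one of the two enantiotopic CH2–O bonds with release of ring strain to give a primary γ-titanoxy radical at C7 or C7', which is captured by the aryl-nickel bromide formed from 6 and zerovalent nickel, after which reductive elimination at nickel makes the aryl–CH2 bond, Et3N·HCl frees the C9 or C9' hydroxyl from titanium, and the same sequence runs again on the remaining ring of 7 or 8. The closest known reaction types are the enantioselective nickel/chiral titanocene reductive arylation of meso-epoxides and the homolytic opening of oxetanes by trivalent titanium, which have been combined neither on an oxetane nor twice within one substrate. No ring is closed: the step opens rings A and B and forms the two skeletal bonds aryl–C7 and aryl–C7'. Neither radical carbon is a stereocentre, so the configuration at C8 and at C8' depends only on which CH2–O bond of its ring is cut, a choice made in both rings by the chiral titanocene pocket and, for whichever ring opens second, also influenced by the centre already present. The step needs selection between enantiotopic CH2–O bonds in both rings and cross-coupling in preference to biaryl formation; two successive catalyst-controlled choices should send mismatched material into the separable (8R,8'S)/(8S,8'R) diastereomer and so raise the enantiomeric purity of the (8R,8'R) product, portionwise addition of 6 keeps aryl-nickel available while the slower oxetane homolysis proceeds, and the benzyl ether on C8' leaves no titanium-bound oxygen next to the C7' radical, which removes the deoxygenative β-elimination open to a free hydroxyl.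

Step 5
Reactants: 9 (2R,3R)-2-(benzyloxy)-2,3-bis{[4-(benzyloxy)-3-methoxyphenyl]methyl}butane-1,4-diol
Product: 10 (2R,3R)-2,3-bis[(4-hydroxy-3-methoxyphenyl)methyl]butane-1,2,4-triol (target)
Conditions: H2 (1–3 atm), Pd(OH)2/C, MeOH/EtOAc, rt
Reagents that add atoms: none
Why: Heterogeneous hydrogenolysis should cleave the O–CH2Ph bonds of the two aryl benzyl ethers and of the tertiary alkyl benzyl ether, whereas C7 and C7' are joined to their rings through carbon only and are not cleaved, and neither stereocentre takes part, so the (2R,3R) configuration is carried through unchanged.

**Compound list**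

1 | oxetan-3-one | O=C1COC1 | starting material
2 | 3-iodooxetane | IC1COC1 | starting material
3 | 3-(oxetan-3-yl)oxetan-3-ol | OC1(C2COC2)COC1 | intermediate
4 | 3-(benzyloxy)-3-(oxetan-3-yl)oxetane (3-(benzyloxy)-3,3'-bioxetane) | c1ccccc1COC1(C2COC2)COC1 | intermediate (key-step precursor)
5 | 4-bromo-2-methoxyphenol | COc1cc(Br)ccc1O | starting material
6 | 1-(benzyloxy)-4-bromo-2-methoxybenzene | COc1cc(Br)ccc1OCc1ccccc1 | intermediate (key-step precursor)
7 | (2R)-2-[3-(benzyloxy)oxetan-3-yl]-3-[4-(benzyloxy)-3-methoxyphenyl]propan-1-ol (ring B opened first) | COc1cc(C[C@H](CO)C2(OCc3ccccc3)COC2)ccc1OCc1ccccc1 | intermediate (not isolated)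
8 | (2R)-2-(benzyloxy)-3-[4-(benzyloxy)-3-methoxyphenyl]-2-(oxetan-3-yl)propan-1-ol (ring A opened first) | C1OCC1[C@@](OCc1ccccc1)(CO)Cc1ccc(OCc2ccccc2)c(OC)c1 | intermediate (not isolated)
9 | (2R,3R)-2-(benzyloxy)-2,3-bis{[4-(benzyloxy)-3-methoxyphenyl]methyl}butane-1,4-diol | COc1cc(C[C@H](CO)[C@@](OCc2ccccc2)(CO)Cc2ccc(OCc3ccccc3)c(OC)c2)ccc1OCc1ccccc1 | intermediate (key-step product)
10 | (2R,3R)-2,3-bis[(4-hydroxy-3-methoxyphenyl)methyl]butane-1,2,4-triol | COc1cc(C[C@H](CO)[C@@](O)(CO)Cc2ccc(O)c(OC)c2)ccc1O | target

**Step count**

Total steps: 5. Longest linear sequence: 4 steps (steps 1, 2, 4, 5); step 3 is a one-step side branch.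

**Steps most likely to fail**

1. Step 4 (proposed new method). Several processes may defeat it:
   - Homolysis of the unactivated oxetane C–O bond may be slower than reductive homocoupling of 6.
   - The titanocene may distinguish the enantiotopic CH2–O bonds poorly in one ring, or with a sense at ring A that does not match the sense at ring B.
   - The hydroxyl freed in the first opening may attack the second, titanium-bound oxetane and close a tetrahydrofuran.
   - The C7' radical may lose its β-benzyloxy group.

   Fallback with known chemistry, setting out from 4 and 6 and returning at 9: bromine–lithium exchange on 6 (n-BuLi, THF, −78 °C) should give [4-(benzyloxy)-3-methoxyphenyl]lithium F1. Addition of 4 and then BF3·OEt2 at −78 °C should open both oxetanes by SN2 attack of the aryllithium at a ring CH2, the established Lewis-acid-promoted opening of oxetanes by organolithium reagents. This gives the stereoisomer mixture of the tri-O-benzyl triol F2 (all four stereoisomers). The like pair would be separated from the unlike pair on silica and resolved by preparative chromatography on a chiral stationary phase to give 9. Catalyst control is given up and replaced by separation.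

2. Step 1. Ketone 1 may be reduced to its ketyl and undergo pinacol coupling before the C–I bond is reduced, or the oxetan-3-yl samarium species may ring-open by β-elimination before it adds.

   Fallback setting out from 1 and returning at 4 (compound 3 and step 2 are bypassed):
   - Knoevenagel condensation of 1 with diethyl malonate (TiCl4, pyridine, THF, 0 °C) should give diethyl 2-(oxetan-3-ylidene)malonate F3.
   - Base-catalysed oxa-Michael addition of benzyl alcohol (cat. NaH, THF, 0 °C), driven by relief of the exocyclic alkene on the four-membered ring, should give diethyl 2-[3-(benzyloxy)oxetan-3-yl]malonate F4.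
   - LiAlH4 (THF, −20 → 0 °C, kept cold to limit retro-addition) should give 2-[3-(benzyloxy)oxetan-3-yl]propane-1,3-diol F5.
   - One-pot monotosylation and Williamson closure (n-BuLi, TsCl, THF, 0 °C; then n-BuLi, 60 °C) should pass through the racemic monotosylate 2-[3-(benzyloxy)oxetan-3-yl]-3-hydroxypropyl 4-methylbenzenesulfonate F6 and close ring B by 4-exo-tet displacement to give 4.

3. Step 5. Hydrogenolysis may stall at the hindered tertiary benzyl ether once the two phenolic benzyl groups are gone.

   Fallback setting out from 9 and returning at 10: single-electron reductive debenzylation with excess lithium 4,4'-di-tert-butylbiphenylide in THF at −78 °C (the excess allows for the two free hydroxyls), then NH4Cl quench. Each benzyl ether radical anion should fragment to the alkoxide or phenoxide and a benzyl fragment without touching the aryl methyl ethers or the stereocentres. No new compound is made on the way.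

**Further compounds**

F1 | step 4 | [4-(benzyloxy)-3-methoxyphenyl]lithium | [Li]c1ccc(OCc2ccccc2)c(OC)c1
F2 | step 4 | 2-(benzyloxy)-2,3-bis{[4-(benzyloxy)-3-methoxyphenyl]methyl}butane-1,4-diol, mixture of all four stereoisomers | COc1cc(CC(CO)C(OCc2ccccc2)(CO)Cc2ccc(OCc3ccccc3)c(OC)c2)ccc1OCc1ccccc1
F3 | step 1 | diethyl 2-(oxetan-3-ylidene)malonate | CCOC(=O)C(C(=O)OCC)=C1COC1
F4 | step 1 | diethyl 2-[3-(benzyloxy)oxetan-3-yl]malonate | CCOC(=O)C(C(=O)OCC)C1(OCc2ccccc2)COC1
F5 | step 1 | 2-[3-(benzyloxy)oxetan-3-yl]propane-1,3-diol | OCC(CO)C1(OCc2ccccc2)COC1
F6 | step 1 | 2-[3-(benzyloxy)oxetan-3-yl]-3-hydroxypropyl 4-methylbenzenesulfonate (racemic) | Cc1ccc(cc1)S(=O)(=O)OCC(CO)C1(OCc2ccccc2)COC1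
F0 | step 5 | none | none
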